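**Plan**
1. Retrosynthetic cuts, in order: the two benzyl C–O bonds on ring A (the dioxygenated benzene ring of the tetralone); C3–C4 of the tetralone (ring-closing bond); C1–C2 and C1–C3 of a cyclopropanol (back to a lactone carbonyl); C1–C8a (CO2 onto an aryllithium); C4–C1' (naphthyllithium onto an aldehyde; naphthalene atoms are primed).
2. Enabling feature: the 4'-hydroxyl of the naphthalene is para to C1', the carbon bonded to C4, so a carbinol at C4 ionises to a naphtho-para-quinone methide with C4 electrophilic. C3 is the β-carbon of the C1 ketone, so a cyclopropanol on C8a delivers it as a homoenol carbon.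
3. Forward order: both aromatic systems are bought and joined at C4; a temporary lactone ring (C1/C4) is turned into a temporary cyclopropane ring; the cyclohexanone ring is closed last at C3–C4; the benzyl groups are then removed.
4. Stereochemistry: the only stereocentre, C4 (S), is set in the ring closure by a chiral phosphoric acid. The racemic carbinol centre is erased in the planar quinone methide, so the step is enantioconvergent.

Key step: step 9

The TRIP antipode that furnishes the (S)-centre in step 9 is the one used.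

**Step 1**
Reactants: 1 5-methoxynaphthalen-1-ol
Product: 2 4-bromo-5-methoxynaphthalen-1-ol
Conditions: NBS (1.0 equiv), MeCN, −20 → 0 °C, dark
Reagents that add atoms: N-bromosuccinimide, O=C1CCC(=O)N1Br
Why: Electrophilic aromatic bromination; the free hydroxyl is the strongest donor and should direct para (C4), the usual outcome for 1-naphthols in a polar solvent.

**Step 2**
Reactants: 2 4-bromo-5-methoxynaphthalen-1-ol
Product: 3 [(4-bromo-5-methoxynaphthalen-1-yl)oxy](tert-butyl)dimethylsilane
Conditions: TBSCl (1.2 equiv), imidazole (2.5 equiv), DMF, rt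
Reagents that add atoms: tert-butyldimethylsilyl chloride, CC(C)(C)[Si](C)(C)Cl
Why: Standard O-silylation; the aryl silyl ether should survive the organolithium and Grignard steps and is removable by fluoride without touching benzyl ethers.

**Step 3**
Reactants: 4 2-bromobenzene-1,4-diol
Product: 5 1,4-bis(benzyloxy)-2-bromobenzene
Conditions: BnBr (2.3 equiv), K2CO3 (3 equiv), DMF, 60 °C, N2
Reagents that add atoms: benzyl bromide, BrCc1ccccc1
Why: Williamson ether synthesis on both phenols; benzyl is chosen because it can be removed at the end without cleaving the naphthyl methyl ether.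

**Step 4**
Reactants: 5 1,4-bis(benzyloxy)-2-bromobenzene
Product: 7 3,6-bis(benzyloxy)-2-bromobenzaldehyde, via aryllithium 6 (not isolated)
Conditions: LiN(iPr)2 (1.1 equiv), THF, −78 °C; DMF (2 equiv), −78 → 0 °C; aq NH4Cl
Reagents that add atoms: N,N-dimethylformamide, CN(C)C=O
Why: Directed ortho-metalation at the proton flanked by bromine and benzyloxy (the most acidic one), followed by formylation; an amide base at −78 °C should avoid bromine–lithium exchange and aryne formation.

**Step 5**
Reactants: 3 [(4-bromo-5-methoxynaphthalen-1-yl)oxy](tert-butyl)dimethylsilane; 7 3,6-bis(benzyloxy)-2-bromobenzaldehyde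
Product: 9 [3,6-bis(benzyloxy)-2-bromophenyl]{4-[(tert-butyldimethylsilyl)oxy]-8-methoxynaphthalen-1-yl}methanol (racemic), via naphthyllithium 8 (not isolated)
Conditions: 3, n-BuLi (1.05 equiv), THF, −78 °C; then 7, −78 → −40 °C; aq NH4Cl
Reagents that add atoms: none
Why: Bromine–lithium exchange followed by 1,2-addition of the aryllithium to the aldehyde forms the C4–C1' bond; the racemic carbinol is acceptable because this centre is erased in step 9.

**Step 6**
Reactants: 9 [3,6-bis(benzyloxy)-2-bromophenyl]{4-[(tert-butyldimethylsilyl)oxy]-8-methoxynaphthalen-1-yl}methanol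
Product: 12 4,7-bis(benzyloxy)-3-{4-[(tert-butyldimethylsilyl)oxy]-8-methoxynaphthalen-1-yl}-2-benzofuran-1(3H)-one (racemic), via dilithio alkoxide 10 (not isolated), via hydroxy acid 11 (not isolated)
Conditions: n-BuLi (2.2 equiv), THF, −78 °C; CO2 (g), −78 → 0 °C; 1 M HCl, rt
Reagents that add atoms: carbon dioxide, O=C=O
Why: O-deprotonation and bromine–lithium exchange give a dianion whose aryl carbon is carboxylated (the future C1); on acidification the γ-hydroxy acid should close spontaneously to the five-membered lactone.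

**Step 7**
Reactants: 12 4,7-bis(benzyloxy)-3-{4-[(tert-butyldimethylsilyl)oxy]-8-methoxynaphthalen-1-yl}-2-benzofuran-1(3H)-one
Product: 13 1-{3,6-bis(benzyloxy)-2-[{4-[(tert-butyldimethylsilyl)oxy]-8-methoxynaphthalen-1-yl}(hydroxy)methyl]phenyl}cyclopropan-1-ol (racemic)
Conditions: EtMgBr (4 equiv, slow addition), Ti(OiPr)4 (1.0 equiv), THF, 0 °C → rt; cold aq NH4Cl
Reagents that add atoms: ethylmagnesium bromide, CC[Mg]Br
Why: Kulinkovich cyclopropanation of a lactone: the titanacyclopropane acts as a 1,2-dicarbanion on the carbonyl and the lactone oxygen is released as the diaryl carbinol, so one operation creates both the homoenol donor and the quinone methide precursor.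

**Step 8**
Reactants: 13 1-{3,6-bis(benzyloxy)-2-[{4-[(tert-butyldimethylsilyl)oxy]-8-methoxynaphthalen-1-yl}(hydroxy)methyl]phenyl}cyclopropan-1-ol
Product: 14 1-{3,6-bis(benzyloxy)-2-[hydroxy(4-hydroxy-8-methoxynaphthalen-1-yl)methyl]phenyl}cyclopropan-1-ol (racemic)
Conditions: TBAF (1.1 equiv), AcOH (1.1 equiv), THF, 0 °C
Reagents that add atoms: none
Why: Fluoride cleavage of the aryl silyl ether; acetic acid buffering should keep the naphtholate from expelling hydroxide early and protect the cyclopropanol from base-induced opening.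

**Step 9**
Reactants: 14 1-{3,6-bis(benzyloxy)-2-[hydroxy(4-hydroxy-8-methoxynaphthalen-1-yl)methyl]phenyl}cyclopropan-1-ol
Product: 16 (4S)-5,8-bis(benzyloxy)-4-(4-hydroxy-8-methoxynaphthalen-1-yl)-3,4-dihydronaphthalen-1(2H)-one, via para-quinone methide 15 (not isolated)
Conditions: TRIP [3,3'-bis(2,4,6-triisopropylphenyl)-1,1'-binaphthyl-2,2'-diyl hydrogen phosphate] (10 mol%, antipode chosen for the 4S configuration), 4 Å MS, toluene (0.02 M), rt → 40 °C
Reagents that add atoms: none
Why: Proposed new method: the chiral phosphoric acid protonates the doubly benzylic hydroxyl of 14 and, with loss of water, gives the hydrogen-bonded naphtho-para-quinone methide 15, whose exocyclic carbon (the future C4) is attacked by the C1–C3 σ-bond of the oxygen-activated cyclopropanol while the phosphate takes the hydroxyl proton, so that the C1 ketone and the aromatic naphthol appear together. The closest known reaction types are the chiral-phosphoric-acid-catalysed 1,6-additions of π-nucleophiles to para-quinone methides generated in situ from para-hydroxybenzyl alcohols, and the Lewis-acid- or metal-promoted ring-opening additions of cyclopropanols as homoenolate equivalents to carbon electrophiles; their union in an intramolecular, enantioselective σ-bond addition is the new element. The cyclohexanone ring closes in the 6-exo-trig mode with respect to the exocyclic C=C of 15, and at the cyclopropane by electrophilic opening of the bond between the carbinol carbon and one CH2 (either CH2 leads to the same product). The C4 stereocentre is controlled by the catalyst alone: the racemic carbinol centre is erased in planar 15, the peri 8'-methoxy group should enforce a single (E) methide geometry with the aryl group turned away from it, and the binaphthyl phosphate held to the quinone methide oxygen and the cyclopropanol O–H should shield one face. The step needs C-attack to win over O-attack and over protic opening of the cyclopropanol: O-attack is reversible under the same acid whereas C–C formation is not, and a weak acid in toluene should not protonate the cyclopropane. The benzyl ethers keep ring A from being oxidised or acting as a competing nucleophile.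

**Step 10**
Reactants: 16 (4S)-5,8-bis(benzyloxy)-4-(4-hydroxy-8-methoxynaphthalen-1-yl)-3,4-dihydronaphthalen-1(2H)-one
Product: 17 (4S)-5,8-dihydroxy-4-(4-hydroxy-8-methoxynaphthalen-1-yl)-3,4-dihydronaphthalen-1(2H)-one
Conditions: H2 (1 atm), Pd/C (10 wt% Pd), EtOAc–MeOH, rt, stopped at full debenzylation
Reagents that add atoms: none
Why: Hydrogenolysis of the two benzyl aryl ethers under neutral conditions, which should leave the methyl ether, the aryl ketone and the non-epimerisable C4–H centre untouched.

**Compound list**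
1 | 5-methoxynaphthalen-1-ol | COc1cccc2c(O)cccc12 | starting material
2 | 4-bromo-5-methoxynaphthalen-1-ol | COc1cccc2c(O)ccc(Br)c12 | intermediate
3 | [(4-bromo-5-methoxynaphthalen-1-yl)oxy](tert-butyl)dimethylsilane | COc1cccc2c(O[Si](C)(C)C(C)(C)C)ccc(Br)c12 | intermediate
4 | 2-bromobenzene-1,4-diol | Oc1ccc(O)c(Br)c1 | starting material
5 | 1,4-bis(benzyloxy)-2-bromobenzene | Brc1cc(OCc2ccccc2)ccc1OCc1ccccc1 | intermediate
6 | [3,6-bis(benzyloxy)-2-bromophenyl]lithium (not isolated) | [Li]c1c(Br)c(OCc2ccccc2)ccc1OCc1ccccc1 | intermediate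
7 | 3,6-bis(benzyloxy)-2-bromobenzaldehyde | O=Cc1c(Br)c(OCc2ccccc2)ccc1OCc1ccccc1 | intermediate
8 | {4-[(tert-butyldimethylsilyl)oxy]-8-methoxynaphthalen-1-yl}lithium (not isolated) | COc1cccc2c(O[Si](C)(C)C(C)(C)C)ccc([Li])c12 | intermediate
9 | [3,6-bis(benzyloxy)-2-bromophenyl]{4-[(tert-butyldimethylsilyl)oxy]-8-methoxynaphthalen-1-yl}methanol (racemic) | COc1cccc2c(O[Si](C)(C)C(C)(C)C)ccc(C(O)c3c(Br)c(OCc4ccccc4)ccc3OCc3ccccc3)c12 | intermediate
10 | lithium [3,6-bis(benzyloxy)-2-lithiophenyl]{4-[(tert-butyldimethylsilyl)oxy]-8-methoxynaphthalen-1-yl}methanolate (not isolated) | COc1cccc2c(O[Si](C)(C)C(C)(C)C)ccc(C(O[Li])c3c([Li])c(OCc4ccccc4)ccc3OCc3ccccc3)c12 | intermediate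
11 | 3,6-bis(benzyloxy)-2-[{4-[(tert-butyldimethylsilyl)oxy]-8-methoxynaphthalen-1-yl}(hydroxy)methyl]benzoic acid (not isolated) | COc1cccc2c(O[Si](C)(C)C(C)(C)C)ccc(C(O)c3c(C(=O)O)c(OCc4ccccc4)ccc3OCc3ccccc3)c12 | intermediate
12 | 4,7-bis(benzyloxy)-3-{4-[(tert-butyldimethylsilyl)oxy]-8-methoxynaphthalen-1-yl}-2-benzofuran-1(3H)-one (racemic) | COc1cccc2c(O[Si](C)(C)C(C)(C)C)ccc(C3OC(=O)c4c(OCc5ccccc5)ccc(OCc5ccccc5)c43)c12 | intermediate
13 | 1-{3,6-bis(benzyloxy)-2-[{4-[(tert-butyldimethylsilyl)oxy]-8-methoxynaphthalen-1-yl}(hydroxy)methyl]phenyl}cyclopropan-1-ol (racemic) | COc1cccc2c(O[Si](C)(C)C(C)(C)C)ccc(C(O)c3c(C4(O)CC4)c(OCc4ccccc4)ccc3OCc3ccccc3)c12 | intermediate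
14 | 1-{3,6-bis(benzyloxy)-2-[hydroxy(4-hydroxy-8-methoxynaphthalen-1-yl)methyl]phenyl}cyclopropan-1-ol (racemic) | COc1cccc2c(O)ccc(C(O)c3c(C4(O)CC4)c(OCc4ccccc4)ccc3OCc3ccccc3)c12 | intermediate
15 | (4E)-4-{[3,6-bis(benzyloxy)-2-(1-hydroxycyclopropyl)phenyl]methylidene}-5-methoxynaphthalen-1(4H)-one (not isolated) | COc1cccc2C(=O)C=C/C(=C\c3c(C4(O)CC4)c(OCc4ccccc4)ccc3OCc3ccccc3)c12 | intermediate
16 | (4S)-5,8-bis(benzyloxy)-4-(4-hydroxy-8-methoxynaphthalen-1-yl)-3,4-dihydronaphthalen-1(2H)-one | COc1cccc2c(O)ccc([C@@H]3CCC(=O)c4c(OCc5ccccc5)ccc(OCc5ccccc5)c43)c12 | intermediate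
17 | (4S)-5,8-dihydroxy-4-(4-hydroxy-8-methoxynaphthalen-1-yl)-3,4-dihydronaphthalen-1(2H)-one | COc1cccc2c(O)ccc([C@@H]3CCC(=O)c4c(O)ccc(O)c43)c12 | target

**Step count**
Total: 10 steps. Longest linear sequence: 8 steps (steps 3, 4, 5, 6, 7, 8, 9, 10 from 4; equally steps 1, 2, 5, 6, 7, 8, 9, 10 from 1).

**Steps most likely to fail**

Step 9 (proposed new method). The cyclopropane σ-bond may be too weak a nucleophile for the quinone methide under a weak chiral acid, or the catalyst may discriminate the two faces of the methide carbon poorly. The fallback sets the C4 centre by a known asymmetric conjugate arylation and closes the ketone ring at C1–C8a instead; it sets out from 3 and 5 and rejoins the route at 16.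
- From 3, a Heck reaction with ethyl acrylate (Pd(OAc)2, P(o-tol)3, Et3N, DMF, 100 °C) should give ethyl (2E)-3-{4-[(tert-butyldimethylsilyl)oxy]-8-methoxynaphthalen-1-yl}prop-2-enoate F1.
- From 5, bromine–lithium exchange (n-BuLi, THF, −78 °C), B(OiPr)3 and aqueous acid should give [2,5-bis(benzyloxy)phenyl]boronic acid F2.
- Rhodium-catalysed asymmetric 1,4-addition of F2 to F1 ([RhCl(C2H4)2]2, a complex of monovalent rhodium, with a chiral diene ligand of the antipode that gives the 3S ester, KOH, dioxane–H2O, 50 °C) should give ethyl (3S)-3-[2,5-bis(benzyloxy)phenyl]-3-{4-[(tert-butyldimethylsilyl)oxy]-8-methoxynaphthalen-1-yl}propanoate F3.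
- LiOH in THF–MeOH–H2O should cleave both the ester and the aryl silyl ether to (3S)-3-[2,5-bis(benzyloxy)phenyl]-3-(4-hydroxy-8-methoxynaphthalen-1-yl)propanoic acid F4.
- (CF3CO)2O in CH2Cl2 at 0 °C should effect intramolecular Friedel–Crafts acylation at the ring-A position ortho to a benzyloxy group. The naphthol is trifluoroacetylated in the flask and thereby deactivated, giving 4-[(1S)-5,8-bis(benzyloxy)-4-oxo-1,2,3,4-tetrahydronaphthalen-1-yl]-5-methoxynaphthalen-1-yl trifluoroacetate F5.
- K2CO3 in MeOH should convert F5 into 16, before step 10.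

Step 7. Insertion of the hindered lactone carbonyl into the titanacyclopropane may be slow, so that direct Grignard addition or reduction takes over. The fallback brings the three-membered ring in intact; it sets out from 9 and rejoins the route at 13, bypassing steps 6 and 7. The dianion 10 (from 9 with n-BuLi, 2.2 equiv, THF, −78 °C) would be added to bromomagnesium 1-ethoxycyclopropan-1-olate F6 (from commercial cyclopropanone ethyl hemiketal and MeMgBr), which releases cyclopropanone F7 in the flask. 1,2-Addition of the aryllithium, a known route to 1-substituted cyclopropanols, should give 13 after aqueous NH4Cl.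

Step 1. Bromination of the free naphthol may give ortho/para mixtures, or over-bromination and oxidation toward the quinone. The fallback introduces the para carbon substituent on the symmetrical diether and differentiates the two oxygens afterwards through the formyl group; it sets out from 1 and rejoins the route at 9.
- Methylation of 1 (MeI, K2CO3, acetone) should give 1,5-dimethoxynaphthalene F8.
- Vilsmeier–Haack formylation (POCl3, DMF, 80 °C) should give 4,8-dimethoxynaphthalene-1-carbaldehyde F9.
- NaSEt in DMF at 100 °C should cleave only the methyl ether para to the formyl group, whose aryloxide is the better leaving group, giving 4-hydroxy-8-methoxynaphthalene-1-carbaldehyde F10.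
- Silylation (TBSCl, imidazole, DMF) should give 4-[(tert-butyldimethylsilyl)oxy]-8-methoxynaphthalene-1-carbaldehyde F11.
- Addition of aryllithium 6 (from 5 and LiN(iPr)2 as in step 4, without the DMF quench) to F11 should give 9.

**Further compounds**
F1 | step 9 | ethyl (2E)-3-{4-[(tert-butyldimethylsilyl)oxy]-8-methoxynaphthalen-1-yl}prop-2-enoate | CCOC(=O)/C=C/c1ccc(O[Si](C)(C)C(C)(C)C)c2cccc(OC)c12
F2 | step 9 | [2,5-bis(benzyloxy)phenyl]boronic acid | OB(O)c1cc(OCc2ccccc2)ccc1OCc1ccccc1
F3 | step 9 | ethyl (3S)-3-[2,5-bis(benzyloxy)phenyl]-3-{4-[(tert-butyldimethylsilyl)oxy]-8-methoxynaphthalen-1-yl}propanoate | COc1cccc2c(O[Si](C)(C)C(C)(C)C)ccc([C@@H](c3cc(OCc4ccccc4)ccc3OCc3ccccc3)CC(=O)OCC)c12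
F4 | step 9 | (3S)-3-[2,5-bis(benzyloxy)phenyl]-3-(4-hydroxy-8-methoxynaphthalen-1-yl)propanoic acid | COc1cccc2c(O)ccc([C@@H](c3cc(OCc4ccccc4)ccc3OCc3ccccc3)CC(=O)O)c12
F5 | step 9 | 4-[(1S)-5,8-bis(benzyloxy)-4-oxo-1,2,3,4-tetrahydronaphthalen-1-yl]-5-methoxynaphthalen-1-yl trifluoroacetate | COc1cccc2c(OC(=O)C(F)(F)F)ccc([C@@H]3CCC(=O)c4c(OCc5ccccc5)ccc(OCc5ccccc5)c43)c12
F6 | step 7 | bromomagnesium 1-ethoxycyclopropan-1-olate | CCOC1(CC1)O[Mg]Br
F7 | step 7 | cyclopropanone | O=C1CC1
F8 | step 1 | 1,5-dimethoxynaphthalene | COc1cccc2c(OC)cccc12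
F9 | step 1 | 4,8-dimethoxynaphthalene-1-carbaldehyde | COc1cccc2c(OC)ccc(C=O)c12
F10 | step 1 | 4-hydroxy-8-methoxynaphthalene-1-carbaldehyde | COc1cccc2c(O)ccc(C=O)c12
F11 | step 1 | 4-[(tert-butyldimethylsilyl)oxy]-8-methoxynaphthalene-1-carbaldehyde | COc1cccc2c(O[Si](C)(C)C(C)(C)C)ccc(C=O)c12
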